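**Retrosynthetic overview**

1. The central (E)-2-alkyl-2-enal is cut by retro-aldol condensation. Ring A and ring B are identical (2S,3S,6R, all-cis), so the target is the self-condensation dimer of one aldehyde, 12-[(2R,5S,6S)-5-hydroxy-6-methylpiperidin-2-yl]dodecanal.
2. In the monomer ring, C3–C4 and N1–C2 are cut together. This gives an (R)-β-amino aldehyde acetal (N1, C6, C5, C4 and the side chain) and 1-(benzyloxy)propan-2-one (C2 with its methyl, C3 with its oxygen), joined by a [4+2] cyclocondensation to a 2,3-dihydropyridine.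
3. Enabling feature: in each ring N1–C2(CH3)–C3(OH) is an aminated α-oxy-acetone unit, and C4 stands 1,3 to N1 through the unsubstituted C5 and C6. One oxidation level up (C2=N1, C3=C4) both bonds are plain carbonyl condensations.
4. Stereochemistry: C6 is set with the (R)-tert-butanesulfinyl auxiliary. C2 and C3 are then set together in one hydrogenation from the face opposite to the C6 chain.
5. Order of ring formation: the piperidine ring is made once (step 7, reduced in step 8). The dimerisation (step 11) turns it into ring A and ring B, so the two bonds of step 7 appear in both rings.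

Key step: step 7

Remark: the target is taken as the free bis-amine. Both rings are numbered N1, C2 (CH3), C3 (OH), C4, C5, C6 (side chain); ring A is on the CH= side of the enal and ring B on the C(CHO)= side.

**Route**

Step 1
Reactants: 1 12-bromododecan-1-ol; 2 benzyl 2,2,2-trichloroacetimidate
Product: 3 benzyl 12-bromododecyl ether
Conditions: CF3SO3H (5 mol%), CH2Cl2/cyclohexane, 0 °C → rt
Reagents that add atoms: 2 benzyl 2,2,2-trichloroacetimidate, ClC(Cl)(Cl)C(=N)OCc1ccccc1
Why: Acid-catalysed O-benzylation with the trichloroacetimidate protects the alcohol without forming an alkoxide, so the primary bromide should not be displaced.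

Step 2
Reactants: 3 benzyl 12-bromododecyl ether; 4 N,N-dimethylformamide
Product: 6 13-(benzyloxy)tridecanal, via Grignard reagent 5 (not isolated)
Conditions: Mg, THF, 40 °C; then 4, 0 °C → rt; aq. HCl
Reagents that add atoms: 4 N,N-dimethylformamide, CN(C)C=O
Why: Grignard formation and formylation with DMF (Bouveault aldehyde synthesis) add the one carbon that becomes ring carbon C6, and the benzyl ether is inert.

Step 3
Reactants: 6 13-(benzyloxy)tridecanal; 7 (R)-2-methylpropane-2-sulfinamide
Product: 8 (R,E)-N-[13-(benzyloxy)tridecylidene]-2-methylpropane-2-sulfinamide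
Conditions: Ti(OEt)4 (2 equiv), THF, rt; aq. NaCl
Reagents that add atoms: 7 (R)-2-methylpropane-2-sulfinamide, CC(C)(C)[S@@](=O)N
Why: Ti(OEt)4-mediated condensation of aldehyde and sulfinamide should give the (E)-N-sulfinyl aldimine while the titanium reagent takes up the water.

Step 4
Reactants: 8 (R,E)-N-[13-(benzyloxy)tridecylidene]-2-methylpropane-2-sulfinamide; 9 methyl acetate
Product: 12 methyl (3R)-15-(benzyloxy)-3-{[(R)-tert-butylsulfinyl]amino}pentadecanoate, via lithium enolate 10 (not isolated), via titanium enolate 11 (not isolated)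
Conditions: 9 (2 equiv), LiN(iPr)2, THF, −78 °C; ClTi(OiPr)3 (4 equiv), −78 °C; then 8, −78 °C; H2O
Reagents that add atoms: 9 methyl acetate, COC(C)=O
Why: Mannich-type addition of the titanium ester enolate through a six-membered chair (Zimmerman–Traxler) transition state with titanium bound to the sulfinyl oxygen should place the nucleophile on the Si face of the (R)-sulfinyl imine and set C3 of 12 (the later ring carbon C6) as R.

Step 5
Reactants: 12 methyl (3R)-15-(benzyloxy)-3-{[(R)-tert-butylsulfinyl]amino}pentadecanoate
Product: 13 (R)-N-[(3R)-15-(benzyloxy)-1-oxopentadecan-3-yl]-2-methylpropane-2-sulfinamide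
Conditions: iBu2AlH (2.2 equiv), CH2Cl2, −78 °C; aq. potassium sodium tartrate
Reagents that add atoms: none
Why: Partial reduction of the methyl ester with iBu2AlH at −78 °C should stop at the aldehyde through the stable tetrahedral aluminate and does not touch the stereocenter.

Step 6
Reactants: 13 (R)-N-[(3R)-15-(benzyloxy)-1-oxopentadecan-3-yl]-2-methylpropane-2-sulfinamide; 14 methanol
Product: 15 (3R)-15-(benzyloxy)-1,1-dimethoxypentadecan-3-amine
Conditions: HCl (4 M in dioxane, 3 equiv), 14 as solvent, 0 °C → rt; aq. NaOH
Reagents that add atoms: 14 methanol, CO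
Why: Acid methanolysis should cleave the N–S bond and convert the aldehyde into its dimethyl acetal in the same flask, so the free β-amino aldehyde (prone to β-elimination and self-condensation) is never handled.

Step 7
Reactants: 15 (3R)-15-(benzyloxy)-1,1-dimethoxypentadecan-3-amine; 16 1-(benzyloxy)propan-2-one
Product: 18 (2R)-5-(benzyloxy)-2-[12-(benzyloxy)dodecyl]-6-methyl-2,3-dihydropyridine, via ketimine 17 (not isolated)
Conditions: 16 (1.5 equiv), 4 Å molecular sieves, toluene, 60 °C; then CF3CO2H (2 equiv), 0 → 25 °C, argon; aq. NaOH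
Reagents that add atoms: 16 1-(benzyloxy)propan-2-one, CC(=O)COCc1ccccc1
Why: Proposed new method: the primary amine of 15 condenses with ketone 16 to ketimine 17 (N1=C2), whose enamine tautomer on the benzyloxy-bearing carbon (C3) attacks the oxocarbenium ion that CF3CO2H frees from the dimethyl acetal (C3–C4), and vinylogous loss of the second methanol should give the conjugated 1-azadiene 18. The closest known reaction types are the Friedländer annulation of 2-aminobenzaldehydes with α-alkoxy ketones (which gives 3-alkoxy-2-methylquinolines) and the β-amino aldehyde/ketone condensation stage of dehydrogenative pyridine syntheses from γ-amino alcohols; new is the aliphatic version that is stopped at the 2,3-dihydropyridine and keeps an sp3 stereocenter. The one ring that closes (the piperidine ring, which becomes both ring A and ring B) does so by 6-(enolendo)-exo-trig attack of enamine carbon C3 on C4 after the intermolecular imine condensation. No stereocenter is created, and C6 is kept because it is not enolisable in any intermediate. The step needs C–C bond formation at the oxygenated α-carbon and not at the methyl group of 16, which the more acidic α-alkoxy C–H and the more substituted, oxygen-stabilised enamine should secure (as in enamine aldol reactions of hydroxyacetone ethers), and it needs exclusion of air so that 18 does not aromatise.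

Step 8
Reactants: 18 (2R)-5-(benzyloxy)-2-[12-(benzyloxy)dodecyl]-6-methyl-2,3-dihydropyridine
Product: 19 (2S,3S,6R)-6-(12-hydroxydodecyl)-2-methylpiperidin-3-ol
Conditions: H2 (4 bar), Pd/C, EtOH, rt; then AcOH, Pd(OH)2/C, H2 (4 bar), 45 °C; filtration, aq. NaOH
Reagents that add atoms: none
Why: Heterogeneous hydrogenation should add hydrogen to C=N and to the enol ether C=C from the ring face opposite to the C6 side chain, which sets C2 and C3 together as all-cis (2S,3S) by substrate control; the amine formed holds back O-benzyl cleavage until acid and Pd(OH)2/C are added, when both benzyl ethers are removed by hydrogenolysis.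

Step 9
Reactants: 19 (2S,3S,6R)-6-(12-hydroxydodecyl)-2-methylpiperidin-3-ol; 20 di-tert-butyl dicarbonate
Product: 21 tert-butyl (2S,3S,6R)-3-hydroxy-6-(12-hydroxydodecyl)-2-methylpiperidine-1-carboxylate
Conditions: 20 (1.5 equiv), Et3N, MeOH, 50 °C
Reagents that add atoms: 20 di-tert-butyl dicarbonate, CC(C)(C)OC(=O)OC(=O)OC(C)(C)C
Why: Carbamate formation should be selective for the secondary amine over the two hydroxyl groups in the absence of an acylation catalyst.

Step 10
Reactants: 21 tert-butyl (2S,3S,6R)-3-hydroxy-6-(12-hydroxydodecyl)-2-methylpiperidine-1-carboxylate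
Product: 22 tert-butyl (2S,3S,6R)-3-hydroxy-2-methyl-6-(12-oxododecyl)piperidine-1-carboxylate
Conditions: TEMPO (10 mol%), PhI(OAc)2 (1.1 equiv), CH2Cl2, rt
Reagents that add atoms: none
Why: Oxoammonium-mediated oxidation (TEMPO/PhI(OAc)2) should be selective for the primary alcohol over the hindered secondary alcohol at C3 and stops at the aldehyde.

Step 11
Reactants: 22 tert-butyl (2S,3S,6R)-3-hydroxy-2-methyl-6-(12-oxododecyl)piperidine-1-carboxylate (two molecules)
Product: 24 N,N'-bis(tert-butoxycarbonyl) derivative of the target enal, via aldol adduct 23 (not isolated)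
Conditions: pyrrolidine (20 mol%), PhCO2H (20 mol%), 4 Å molecular sieves, toluene, 50 °C
Reagents that add atoms: none
Why: Amine/acid-catalysed aldol self-condensation copies the presumed biogenesis of the central enal; the α-branched (E)-enal (CHO trans to the β-alkyl chain) is the thermodynamic product and has no α-hydrogen left, which should limit further condensation.

Step 12
Reactants: 24 N,N'-bis(tert-butoxycarbonyl) derivative of the target enal
Product: 25 (2E)-14-[(2R,5S,6S)-5-hydroxy-6-methylpiperidin-2-yl]-2-{10-[(2R,5S,6S)-5-hydroxy-6-methylpiperidin-2-yl]decyl}tetradec-2-enal (CNP0177491.1)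
Conditions: CF3CO2H/CH2Cl2 (1:4), 0 °C → rt; aq. NaOH
Reagents that add atoms: none
Why: Acidolysis of both tert-butyl carbamates should leave the enal, the alcohols and all six stereocenters untouched and give the free bis-amine after neutralisation.

**Compound list**

1 | 12-bromododecan-1-ol | OCCCCCCCCCCCCBr | starting material
2 | benzyl 2,2,2-trichloroacetimidate | ClC(Cl)(Cl)C(=N)OCc1ccccc1 | starting material
3 | benzyl 12-bromododecyl ether | BrCCCCCCCCCCCCOCc1ccccc1 | intermediate
4 | N,N-dimethylformamide | CN(C)C=O | starting material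
5 | [12-(benzyloxy)dodecyl]magnesium bromide (not isolated) | Br[Mg]CCCCCCCCCCCCOCc1ccccc1 | intermediate
6 | 13-(benzyloxy)tridecanal | O=CCCCCCCCCCCCCOCc1ccccc1 | intermediate
7 | (R)-2-methylpropane-2-sulfinamide | CC(C)(C)[S@@](=O)N | starting material
8 | (R,E)-N-[13-(benzyloxy)tridecylidene]-2-methylpropane-2-sulfinamide | CC(C)(C)[S@@](=O)/N=C/CCCCCCCCCCCCOCc1ccccc1 | intermediate
9 | methyl acetate | COC(C)=O | starting material
10 | lithium 1-methoxyethen-1-olate (not isolated) | [Li+].[O-]C(=C)OC | intermediate
11 | (1-methoxyethenyloxy)tri(propan-2-yloxy)titanium (not isolated) | COC(=C)O[Ti](OC(C)C)(OC(C)C)OC(C)C | intermediate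
12 | methyl (3R)-15-(benzyloxy)-3-{[(R)-tert-butylsulfinyl]amino}pentadecanoate | COC(=O)C[C@H](N[S@](=O)C(C)(C)C)CCCCCCCCCCCCOCc1ccccc1 | intermediate
13 | (R)-N-[(3R)-15-(benzyloxy)-1-oxopentadecan-3-yl]-2-methylpropane-2-sulfinamide | O=CC[C@H](N[S@](=O)C(C)(C)C)CCCCCCCCCCCCOCc1ccccc1 | intermediate
14 | methanol | CO | starting material
15 | (3R)-15-(benzyloxy)-1,1-dimethoxypentadecan-3-amine | COC(OC)C[C@H](N)CCCCCCCCCCCCOCc1ccccc1 | intermediate
16 | 1-(benzyloxy)propan-2-one | CC(=O)COCc1ccccc1 | starting material
17 | (3R)-15-(benzyloxy)-N-[1-(benzyloxy)propan-2-ylidene]-1,1-dimethoxypentadecan-3-amine (ketimine, not isolated) | COC(OC)C[C@H](N=C(C)COCc1ccccc1)CCCCCCCCCCCCOCc1ccccc1 | intermediate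
18 | (2R)-5-(benzyloxy)-2-[12-(benzyloxy)dodecyl]-6-methyl-2,3-dihydropyridine | CC1=N[C@H](CCCCCCCCCCCCOCc2ccccc2)CC=C1OCc1ccccc1 | intermediate
19 | (2S,3S,6R)-6-(12-hydroxydodecyl)-2-methylpiperidin-3-ol | C[C@@H]1N[C@H](CCCCCCCCCCCCO)CC[C@@H]1O | intermediate
20 | di-tert-butyl dicarbonate | CC(C)(C)OC(=O)OC(=O)OC(C)(C)C | starting material
21 | tert-butyl (2S,3S,6R)-3-hydroxy-6-(12-hydroxydodecyl)-2-methylpiperidine-1-carboxylate | C[C@@H]1N(C(=O)OC(C)(C)C)[C@H](CCCCCCCCCCCCO)CC[C@@H]1O | intermediate
22 | tert-butyl (2S,3S,6R)-3-hydroxy-2-methyl-6-(12-oxododecyl)piperidine-1-carboxylate | C[C@@H]1N(C(=O)OC(C)(C)C)[C@H](CCCCCCCCCCCC=O)CC[C@@H]1O | intermediate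
23 | aldol adduct of two molecules of 22 (3-hydroxy aldehyde, mixture at the two new carbons, not isolated) | C[C@@H]1N(C(=O)OC(C)(C)C)[C@H](CCCCCCCCCCCC(O)C(C=O)CCCCCCCCCC[C@@H]2CC[C@H](O)[C@H](C)N2C(=O)OC(C)(C)C)CC[C@@H]1O | intermediate
24 | N,N'-bis(tert-butoxycarbonyl) derivative of the target enal | C[C@@H]1N(C(=O)OC(C)(C)C)[C@H](CCCCCCCCCCC/C=C(/C=O)CCCCCCCCCC[C@@H]2CC[C@H](O)[C@H](C)N2C(=O)OC(C)(C)C)CC[C@@H]1O | intermediate
25 | (2E)-14-[(2R,5S,6S)-5-hydroxy-6-methylpiperidin-2-yl]-2-{10-[(2R,5S,6S)-5-hydroxy-6-methylpiperidin-2-yl]decyl}tetradec-2-enal | C[C@@H]1N[C@H](CCCCCCCCCCC/C=C(/C=O)CCCCCCCCCC[C@@H]2CC[C@H](O)[C@H](C)N2)CC[C@@H]1O | target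

**Step count and risks**

Total step count: 12. Longest linear sequence: 12 (the route is linear; both halves of the target come from aldehyde 22).

Steps most likely to fail:

Step 7 (proposed new method). What may go wrong: C–C bond formation at the methyl carbon of the ketimine instead of C3; β-elimination of the amine once the aldehyde is unmasked, with loss of material and of the C6 configuration; or oligomerisation by intermolecular condensation. The fallback uses known chemistry, sets out from 13 and comes back at 18. Commercial dimethyl (1-diazo-2-oxopropyl)phosphonate and benzyl alcohol should give, by Rh2(OAc)4-catalysed O–H insertion (CH2Cl2, 40 °C), dimethyl [1-(benzyloxy)-2-oxopropyl]phosphonate F1. Its sodium salt (NaH, THF, 0 °C) should react with aldehyde 13 in a Horner–Wadsworth–Emmons olefination to give (R)-N-[(6R)-3,18-bis(benzyloxy)-2-oxooctadec-3-en-6-yl]-2-methylpropane-2-sulfinamide F2 as an E/Z mixture, so that C3=C4 is made first and its regiochemistry is fixed by the phosphonate. HCl in MeOH should then remove the sulfinyl group and give (6R)-6-amino-3,18-bis(benzyloxy)octadec-3-en-2-one F3 as its hydrochloride, whose enol ether double bond can equilibrate by reversible conjugate addition of methanol. After neutralisation with NaOH (MeOH, 40 °C) the isomer with amine and ketone on the same side should close by intramolecular imine condensation to 18.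

Step 8. What may go wrong: cleavage of the benzyl enol ether before its C=C bond is saturated, so that C3 is no longer set by syn-addition; disproportionation of the dihydropyridine to the pyridine on the catalyst; or poor facial selectivity. The fallback sets out from 18 and comes back at 21. NaBH4 (MeOH, 0 °C) should reduce only the C=N bond, by axial hydride attack, to (2R,6S)-5-(benzyloxy)-2-[12-(benzyloxy)dodecyl]-6-methyl-1,2,3,6-tetrahydropyridine F4, which is not isolated. Aqueous HCl should hydrolyse its enol ether to (2S,6R)-6-[12-(benzyloxy)dodecyl]-2-methylpiperidin-3-one F5 (free base after NaOH), in which C2 is epimerisable and should settle in the diequatorial 2,6-cis form. Di-tert-butyl dicarbonate 20 should give tert-butyl (2S,6R)-6-[12-(benzyloxy)dodecyl]-2-methyl-3-oxopiperidine-1-carboxylate F6. LiBH(sBu)3 (THF, −78 °C) should attack the ketone from the face opposite to the axial 2-methyl group and give the 2,3-cis alcohol tert-butyl (2S,3S,6R)-6-[12-(benzyloxy)dodecyl]-3-hydroxy-2-methylpiperidine-1-carboxylate F7. Hydrogenolysis of the remaining benzyl ether (H2, Pd(OH)2/C, EtOAc) should then give 21.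

Step 11. What may go wrong: further Michael or aldol reaction of the enal with unreacted aldehyde (oligomers), or incomplete dehydration of the aldol adduct. The fallback sets out from 22 and comes back at 24. One portion of 22 is α-methylenated with aqueous formaldehyde (pyrrolidine and propionic acid as catalysts, iPrOH, 45 °C; Mannich condensation and elimination) to the 2-substituted acrolein tert-butyl (2S,3S,6R)-6-(10-formylundec-10-en-1-yl)-3-hydroxy-2-methylpiperidine-1-carboxylate F8. A second portion is converted by Wittig methylenation (Ph3PCH3Br, KOtBu, THF) to the terminal alkene tert-butyl (2S,3S,6R)-3-hydroxy-2-methyl-6-(tridec-12-en-1-yl)piperidine-1-carboxylate F9. Cross-metathesis of F8 with an excess of F9 (second-generation Hoveyda–Grubbs catalyst, CH2Cl2, 40 °C) should give the trisubstituted (E)-enal 24 directly, with donor and acceptor roles fixed by the two partners.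

**Further compounds**

F1 | step 7 | dimethyl [1-(benzyloxy)-2-oxopropyl]phosphonate | COP(=O)(OC)C(OCc1ccccc1)C(C)=O
F2 | step 7 | (R)-N-[(6R)-3,18-bis(benzyloxy)-2-oxooctadec-3-en-6-yl]-2-methylpropane-2-sulfinamide | CC(=O)C(OCc1ccccc1)=CC[C@H](N[S@](=O)C(C)(C)C)CCCCCCCCCCCCOCc1ccccc1
F3 | step 7 | (6R)-6-amino-3,18-bis(benzyloxy)octadec-3-en-2-one | CC(=O)C(OCc1ccccc1)=CC[C@H](N)CCCCCCCCCCCCOCc1ccccc1
F4 | step 8 | (2R,6S)-5-(benzyloxy)-2-[12-(benzyloxy)dodecyl]-6-methyl-1,2,3,6-tetrahydropyridine | C[C@@H]1N[C@H](CCCCCCCCCCCCOCc2ccccc2)CC=C1OCc1ccccc1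
F5 | step 8 | (2S,6R)-6-[12-(benzyloxy)dodecyl]-2-methylpiperidin-3-one | C[C@@H]1N[C@H](CCCCCCCCCCCCOCc2ccccc2)CCC1=O
F6 | step 8 | tert-butyl (2S,6R)-6-[12-(benzyloxy)dodecyl]-2-methyl-3-oxopiperidine-1-carboxylate | C[C@@H]1N(C(=O)OC(C)(C)C)[C@H](CCCCCCCCCCCCOCc2ccccc2)CCC1=O
F7 | step 8 | tert-butyl (2S,3S,6R)-6-[12-(benzyloxy)dodecyl]-3-hydroxy-2-methylpiperidine-1-carboxylate | C[C@@H]1N(C(=O)OC(C)(C)C)[C@H](CCCCCCCCCCCCOCc2ccccc2)CC[C@@H]1O
F8 | step 11 | tert-butyl (2S,3S,6R)-6-(10-formylundec-10-en-1-yl)-3-hydroxy-2-methylpiperidine-1-carboxylate | C[C@@H]1N(C(=O)OC(C)(C)C)[C@H](CCCCCCCCCCC(=C)C=O)CC[C@@H]1O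
F9 | step 11 | tert-butyl (2S,3S,6R)-3-hydroxy-2-methyl-6-(tridec-12-en-1-yl)piperidine-1-carboxylate | C[C@@H]1N(C(=O)OC(C)(C)C)[C@H](CCCCCCCCCCCC=C)CC[C@@H]1O
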